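**Plan**

1. The target is read as a 3-exo-hydroxy-6-exo-isopropylnorbornane (C1 quaternary bridgehead, C2 H2, C3 H–OH, C4 bridgehead CH, C5 H2, C6 H–iPr, C7 one-carbon bridge CH). Its C1–C7 bond is shared with cyclohexane ring C, which is trans-fused to ring D (CHBr, C–CH3, C(CH3)OH).
2. Cuts, in retrosynthetic order: C–Br (from an alkenyl bromide), the carbinol C–CH3 (MeMgBr on a ring D ketone), C3–OH (from C3=O); then C4–C5 (enolate alkylation, ring A); then removal of C4 (cyclopentanone back to cyclobutanone); then C2–C3 and C7–C1 together (ketene + alkene [2+2]); then the two arms on ring D.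
3. Enabling feature: in ring B (C1, C2, C3, C4, C7) the carbonyl-level C3 and C7 flank C4, so taking out C4 leaves the cyclobutanone C3(=O)–C7–C1–C2, the adduct of a ketene C7=C3=O and a 1,1-disubstituted alkene C1=C2. C7 and C1 are also joined through the four other atoms of ring C, two of which are adjacent carbons of ring D, so the cycloaddition is intramolecular and closes ring C as well.
4. Forward: ring D from p-benzoquinone mono(ethylene ketal); then [2+2] (ring C and the four-membered ring); one-carbon ring expansion (ring B); intramolecular alkylation (ring A); reduction, deketalization, MeMgBr, hydrogen-atom-transfer hydrogenation of the alkenyl bromide.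
5. Stereochemistry: a catalyst sets the ring D junction CH and an oxazolidinone auxiliary sets C6. The rest is relayed: trans alkylation (quaternary ring D carbon), chair closure (C7, C1), bridging (C4), endo hydride (C3), equatorial Grignard attack (carbinol), axial H-atom delivery (CHBr).

Key step: step 13

Remark: the catalyst enantiomer in step 1 is chosen by analogy with cyclohex-2-enone, on the assumption that the spiro ketal does not change the sense of induction.

**Route**

Step 1
Reactants: 1 1,4-dioxaspiro[4.5]deca-6,9-dien-8-one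
Product: 2 dimethyl 2-[(6R)-8-oxo-1,4-dioxaspiro[4.5]dec-9-en-6-yl]propanedioate
Conditions: dimethyl malonate, LiAl[(R)-binaphthoxide]2 (5 mol %), KOtBu (4.5 mol %), 4 Å MS, THF, 0 °C to rt
Reagents that add atoms: dimethyl malonate, COC(=O)CC(=O)OC
Why: Catalytic asymmetric Michael addition of a malonate to a cyclic enone; the two enone units of 1 are homotopic, so one addition desymmetrizes the dienone and the catalyst's face selection should set the ring D junction CH.

Step 2
Reactants: 2 dimethyl 2-[(6R)-8-oxo-1,4-dioxaspiro[4.5]dec-9-en-6-yl]propanedioate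
Product: 3 methyl 2-[(6R)-8-oxo-1,4-dioxaspiro[4.5]dec-9-en-6-yl]acetate
Conditions: NaCl, DMSO, H2O, 150 °C
Reagents that add atoms: none
Why: Krapcho dealkoxycarbonylation is neutral, so the acid-labile enone ketal and the stereocenter should survive.

Step 3
Reactants: 3 methyl 2-[(6R)-8-oxo-1,4-dioxaspiro[4.5]dec-9-en-6-yl]acetate
Product: 4 methyl 2-[(6S,7S)-7-methyl-8-oxo-1,4-dioxaspiro[4.5]dec-9-en-6-yl]acetate (trans isomer shown)
Conditions: LiHMDS, THF, -78 °C; MeI, -78 to -40 °C
Reagents that add atoms: iodomethane, CI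
Why: Kinetic enolate alkylation at the only enolizable ketone position (the ketal carbon blocks the γ-side) should give the 7-methyl ketone; this centre is made planar again in step 8, so its configuration does not matter.

Step 4
Reactants: 5 (4S)-4-benzyl-3-(3-methylbutanoyl)-1,3-oxazolidin-2-one
Product: 6 (4S)-4-benzyl-3-[(2R)-2-(hydroxymethyl)-3-methylbutanoyl]-1,3-oxazolidin-2-one
Conditions: TiCl4, iPr2NEt, CH2Cl2, 0 °C; then 1,3,5-trioxane, TiCl4, 0 °C
Reagents that add atoms: 1,3,5-trioxane, C1OCOCO1
Why: Evans titanium-enolate hydroxymethylation (aldol-type addition to formaldehyde); the chelated Z-enolate is attacked on the face away from the benzyl group, which should give the (2R) centre that becomes C6.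

Step 5
Reactants: 6 (4S)-4-benzyl-3-[(2R)-2-(hydroxymethyl)-3-methylbutanoyl]-1,3-oxazolidin-2-one
Product: 7 (2R)-2-(hydroxymethyl)-N-methoxy-N,3-dimethylbutanamide
Conditions: MeNH(OMe)·HCl, AlMe3, CH2Cl2, -10 °C to rt
Reagents that add atoms: N,O-dimethylhydroxylamine hydrochloride, CNOC.Cl
Why: Weinreb transamidation with the aluminium amide, assisted by the free β-hydroxyl, should remove the auxiliary without epimerization.

Step 6
Reactants: 7 (2R)-2-(hydroxymethyl)-N-methoxy-N,3-dimethylbutanamide
Product: 8 (2R)-2-{[tert-butyl(dimethyl)silyl]oxymethyl}-N-methoxy-N,3-dimethylbutanamide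
Conditions: TBSCl, imidazole, DMF, rt
Reagents that add atoms: tert-butyl(chloro)dimethylsilane, CC(C)(C)[Si](C)(C)Cl
Why: Standard silylation of a primary alcohol; the ether masks the future leaving-group site (C5) until step 15.

Step 7
Reactants: 8 (2R)-2-{[tert-butyl(dimethyl)silyl]oxymethyl}-N-methoxy-N,3-dimethylbutanamide
Product: 9 (4R)-4-{[tert-butyl(dimethyl)silyl]oxymethyl}-5-methyl-2-(trimethylsilyl)hex-1-en-3-one
Conditions: (1-bromoethenyl)trimethylsilane, Mg, THF; then 8, -20 to 0 °C
Reagents that add atoms: (1-bromoethenyl)trimethylsilane, C=C(Br)[Si](C)(C)C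
Why: Weinreb ketone synthesis; the chelated tetrahedral intermediate prevents over-addition and should give the α-silyl vinyl ketone needed for an aprotic Michael addition.

Step 8
Reactants: 4 methyl 2-[(6S,7S)-7-methyl-8-oxo-1,4-dioxaspiro[4.5]dec-9-en-6-yl]acetate; 9 (4R)-4-{[tert-butyl(dimethyl)silyl]oxymethyl}-5-methyl-2-(trimethylsilyl)hex-1-en-3-one
Product: 11 methyl 2-[(6S,7S)-7-[(4R)-4-{[tert-butyl(dimethyl)silyl]oxymethyl}-5-methyl-3-oxohexyl]-7-methyl-8-oxo-1,4-dioxaspiro[4.5]dec-9-en-6-yl]acetate, via α-silyl ketone adduct 10 (not isolated)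
Conditions: LiHMDS, THF, -78 to -30 °C; 9, -78 °C; AcOH; then KF (cat.), MeOH, rt
Reagents that add atoms: none
Why: Stork–Ganem-type Michael addition of a regiodefined lithium enolate to an α-silyl vinyl ketone; the acceptor should approach the tetrasubstituted enolate anti to the neighbouring acetate arm, which sets the quaternary carbon with methyl cis to that arm, and the silyl group (removed by fluoride-catalysed methanolysis) suppresses polymerization and a second Michael closure onto the ring enone.

Step 9
Reactants: 11 methyl 2-[(6S,7S)-7-[(4R)-4-{[tert-butyl(dimethyl)silyl]oxymethyl}-5-methyl-3-oxohexyl]-7-methyl-8-oxo-1,4-dioxaspiro[4.5]dec-9-en-6-yl]acetate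
Product: 12 methyl 2-[(6S,7S)-7-[(4S)-4-{[tert-butyl(dimethyl)silyl]oxymethyl}-5-methyl-3-methylidenehexyl]-7-methyl-8-oxo-1,4-dioxaspiro[4.5]dec-9-en-6-yl]acetate
Conditions: Cp2TiMe2, toluene, 70 °C
Reagents that add atoms: dimethyltitanocene, C[Ti](C)(C1C=CC=C1)C1C=CC=C1
Why: Petasis methylenation; the non-basic titanium carbene should react with the side-chain ketone faster than with the conjugated, α-quaternary ring ketone or the ester, without epimerizing the adjacent centre or eliminating the β-silyloxy group.

Step 10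
Reactants: 12 methyl 2-[(6S,7S)-7-[(4S)-4-{[tert-butyl(dimethyl)silyl]oxymethyl}-5-methyl-3-methylidenehexyl]-7-methyl-8-oxo-1,4-dioxaspiro[4.5]dec-9-en-6-yl]acetate
Product: 13 methyl 2-[(6S,7S)-7-[(4S)-4-{[tert-butyl(dimethyl)silyl]oxymethyl}-5-methyl-3-methylidenehexyl]-7-methyl-8-{[(trifluoromethyl)sulfonyl]oxy}-1,4-dioxaspiro[4.5]dec-8-en-6-yl]acetate
Conditions: Li[HB(sec-Bu)3], THF, -78 °C; then PhNTf2, -78 to 0 °C
Reagents that add atoms: N-phenylbis(trifluoromethanesulfonimide), O=S(=O)(N(c1ccccc1)S(=O)(=O)C(F)(F)F)C(F)(F)F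
Why: Conjugate reduction of the enone by a bulky borohydride with trapping of the regiodefined enolate as the enol triflate; 1,2-attack is disfavoured at a carbonyl flanked by a quaternary carbon, and the isolated alkene and ester should be untouched.

Step 11
Reactants: 13 enol triflate (name as in step 10)
Product: 14 methyl 2-[(6S,7S)-8-bromo-7-[(4S)-4-{[tert-butyl(dimethyl)silyl]oxymethyl}-5-methyl-3-methylidenehexyl]-7-methyl-1,4-dioxaspiro[4.5]dec-8-en-6-yl]acetate
Conditions: [Cp*Ru(NCMe)3]OTf (5 mol %), LiBr, 1,3-dimethylimidazolidin-2-one, 100 °C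
Reagents that add atoms: lithium bromide, [Li+].[Br-]
Why: Ruthenium-catalysed exchange of an alkenyl triflate for bromide should give the alkenyl bromide that carries the bromine to the end; any ester demethylation by bromide converges on 15.

Step 12
Reactants: 14 alkenyl bromide ester (name as in step 11)
Product: 15 2-[(6S,7S)-8-bromo-7-[(4S)-4-{[tert-butyl(dimethyl)silyl]oxymethyl}-5-methyl-3-methylidenehexyl]-7-methyl-1,4-dioxaspiro[4.5]dec-8-en-6-yl]acetic acid
Conditions: LiOH, THF/MeOH/H2O, rt; then dilute HCl to pH 4, 0 °C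
Reagents that add atoms: lithium hydroxide, [Li+].[OH-]
Why: Saponification of an unhindered methyl ester; the silyl ether, ketal and alkenyl bromide should tolerate it.

Step 13
Reactants: 15 alkenyl bromide acid (name as in step 12)
Product: 18 tricyclic cyclobutanone (ring D bromoalkene ketal, new ring C trans-fused to it, cyclobutanone cis-fused to ring C; C7–H anti to the ring C/D junction H and cis to the C6 arm on quaternary C1), via acid chloride 16 (not isolated), via ketene 17 (not isolated)
Conditions: Me2C=C(Cl)NMe2, CH2Cl2, 0 °C; then slow addition to Et3N, toluene, 110 °C (0.005 M)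
Reagents that add atoms: none
Why: Dehydrochlorination of acid chloride 16 gives aldoketene 17, whose carbonyl carbon (future C3) bonds to the terminal CH2 (C2) of the 1,1-disubstituted alkene while the ketene α-carbon (C7) bonds to the disubstituted alkene carbon (C1) in a concerted, asynchronous [π2s + π2a] cycloaddition; the closest known reaction type is the thermal intramolecular ketene–alkene [2+2] cycloaddition. The four-membered ring closes in the fused mode that the alkene polarization dictates (charge builds on the disubstituted carbon), and ring C closes at the same time as a six-membered ring through the C7–C1 bond, because the ketene and alkene arms sit trans-diequatorial on adjacent ring D carbons. C7 and C1 are set by a chair-like ring C transition state: the ketene carbonyl carbon takes the equatorial site at C7, away from the axial angular methyl, and the branched C6 arm takes the equatorial site at C1, which forces the cis-fused cyclobutanone with C7–H anti to the junction hydrogen. The step needs selectivity for the electron-rich 1,1-dialkyl alkene over the bromoalkene and over ketene dimerization; the bromine-deactivated, geometrically remote ring D alkene and slow addition at high dilution should secure this.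

Step 14
Reactants: 18 tricyclic cyclobutanone
Product: 20 cis-fused cyclopentanone (C3=O flanked by C2 H2 and new C4 H2; C4 bonded to C7), via oxaspirohexane 19 (not isolated)
Conditions: Me3S+ I-, n-BuLi, THF, -10 °C; 18, 0 °C; then LiI, 60 °C
Reagents that add atoms: trimethylsulfonium iodide, C[S+](C)C.[I-]
Why: Corey–Chaykovsky epoxidation of the strained ketone, then iodide-promoted semipinacol ring expansion of the oxaspirohexane; the more substituted α-carbon (C7, secondary) should migrate in preference to C2 (primary), with retention at C7 and relief of four-ring strain, and either spiro epimer of 19 converges.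

Step 15
Reactants: 20 cis-fused cyclopentanone
Product: 21 primary tosylate of 20 (C5–OTs)
Conditions: TsF, DBU (20 mol %), MeCN, rt
Reagents that add atoms: 4-methylbenzenesulfonyl fluoride, Cc1ccc(cc1)S(=O)(=O)F
Why: Base-catalysed exchange of a silyl ether for a sulfonate with a sulfonyl fluoride, driven by Si–F bond formation, should give the tosylate directly without a free alcohol.

Step 16
Reactants: 21 primary tosylate
Product: 22 norbornan-3-one (rings A to D complete; C3=O, ring D as bromoalkene ketal)
Conditions: KOtBu, t-BuOH/THF, 0 °C to rt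
Reagents that add atoms: none
Why: Intramolecular enolate alkylation to a norbornanone; only the C4 enolate can reach C5 (the C2 enolate would close a four-membered ring and O-alkylation would need a bridgehead enol ether), and the bridge geometry fixes the new C4 centre.

Step 17
Reactants: 22 norbornan-3-one
Product: 24 3-exo-hydroxy ring D ketone (bromoalkene retained), via exo-alcohol ketal 23 (not isolated)
Conditions: NaBH4, MeOH, 0 °C; then 2 M HCl, acetone, rt
Reagents that add atoms: water, O
Why: Hydride reduction from the endo face, the exo face being shielded by the ring C carbon on C7 that lies syn to the carbonyl bridge (the camphor-to-isoborneol pattern), should give the exo alcohol; aqueous acid then hydrolyses the dioxolane.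

Step 18
Reactants: 24 3-exo-hydroxy ring D ketone
Product: 25 diol alkenyl bromide (tertiary methyl carbinol in place)
Conditions: MeMgBr, CeCl3, THF, -78 to 0 °C
Reagents that add atoms: methylmagnesium bromide, C[Mg]Br
Why: Cerium-mediated Grignard 1,2-addition; axial approach is blocked by the syn-axial angular methyl, so equatorial attack should give the axial hydroxyl and equatorial methyl of the target.

Step 19
Reactants: 25 diol alkenyl bromide
Product: 26 target CNP0317598.2
Conditions: Mn(dpm)3 (10 mol %), PhSiH3, t-BuOOH, i-PrOH, rt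
Reagents that add atoms: none
Why: Metal-hydride hydrogen-atom-transfer hydrogenation of a haloalkene; H adds first to the unsubstituted alkene carbon, and the α-bromo radical should accept the second H axially, on the face opposite the axial angular methyl, which gives the equatorial bromide without C–Br cleavage.

**Compound list**

1 | 1,4-dioxaspiro[4.5]deca-6,9-dien-8-one | O=C1C=CC2(OCCO2)C=C1 | starting material
2 | dimethyl 2-[(6R)-8-oxo-1,4-dioxaspiro[4.5]dec-9-en-6-yl]propanedioate | COC(=O)C(C(=O)OC)[C@H]1CC(=O)C=CC12OCCO2 | intermediate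
3 | methyl 2-[(6R)-8-oxo-1,4-dioxaspiro[4.5]dec-9-en-6-yl]acetate | COC(=O)C[C@H]1CC(=O)C=CC12OCCO2 | intermediate
4 | methyl 2-[(6S,7S)-7-methyl-8-oxo-1,4-dioxaspiro[4.5]dec-9-en-6-yl]acetate | C[C@H]1[C@H](CC(=O)OC)C2(OCCO2)C=CC1=O | intermediate
5 | (4S)-4-benzyl-3-(3-methylbutanoyl)-1,3-oxazolidin-2-one | CC(C)CC(=O)N1[C@@H](Cc2ccccc2)COC1=O | starting material
6 | (4S)-4-benzyl-3-[(2R)-2-(hydroxymethyl)-3-methylbutanoyl]-1,3-oxazolidin-2-one | CC(C)[C@H](CO)C(=O)N1[C@@H](Cc2ccccc2)COC1=O | intermediate
7 | (2R)-2-(hydroxymethyl)-N-methoxy-N,3-dimethylbutanamide | CC(C)[C@H](CO)C(=O)N(C)OC | intermediate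
8 | (2R)-2-{[tert-butyl(dimethyl)silyl]oxymethyl}-N-methoxy-N,3-dimethylbutanamide | CC(C)[C@H](CO[Si](C)(C)C(C)(C)C)C(=O)N(C)OC | intermediate
9 | (4R)-4-{[tert-butyl(dimethyl)silyl]oxymethyl}-5-methyl-2-(trimethylsilyl)hex-1-en-3-one | C=C([Si](C)(C)C)C(=O)[C@@H](CO[Si](C)(C)C(C)(C)C)C(C)C | intermediate
10 | α-silyl ketone adduct (11 with SiMe3 on the CH2 next to the side-chain ketone; epimers at that carbon) | CC(C)[C@H](CO[Si](C)(C)C(C)(C)C)C(=O)C([Si](C)(C)C)C[C@@]1(C)[C@H](CC(=O)OC)C2(OCCO2)C=CC1=O | intermediate
11 | methyl 2-[(6S,7S)-7-[(4R)-4-{[tert-butyl(dimethyl)silyl]oxymethyl}-5-methyl-3-oxohexyl]-7-methyl-8-oxo-1,4-dioxaspiro[4.5]dec-9-en-6-yl]acetate | CC(C)[C@H](CO[Si](C)(C)C(C)(C)C)C(=O)CC[C@@]1(C)[C@H](CC(=O)OC)C2(OCCO2)C=CC1=O | intermediate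
12 | methyl 2-[(6S,7S)-7-[(4S)-4-{[tert-butyl(dimethyl)silyl]oxymethyl}-5-methyl-3-methylidenehexyl]-7-methyl-8-oxo-1,4-dioxaspiro[4.5]dec-9-en-6-yl]acetate | CC(C)[C@H](CO[Si](C)(C)C(C)(C)C)C(=C)CC[C@@]1(C)[C@H](CC(=O)OC)C2(OCCO2)C=CC1=O | intermediate
13 | enol triflate: methyl 2-[(6S,7S)-7-[(4S)-4-{[tert-butyl(dimethyl)silyl]oxymethyl}-5-methyl-3-methylidenehexyl]-7-methyl-8-{[(trifluoromethyl)sulfonyl]oxy}-1,4-dioxaspiro[4.5]dec-8-en-6-yl]acetate | CC(C)[C@H](CO[Si](C)(C)C(C)(C)C)C(=C)CC[C@@]1(C)[C@H](CC(=O)OC)C2(OCCO2)CC=C1OS(=O)(=O)C(F)(F)F | intermediate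
14 | alkenyl bromide ester: methyl 2-[(6S,7S)-8-bromo-7-[(4S)-4-{[tert-butyl(dimethyl)silyl]oxymethyl}-5-methyl-3-methylidenehexyl]-7-methyl-1,4-dioxaspiro[4.5]dec-8-en-6-yl]acetate | CC(C)[C@H](CO[Si](C)(C)C(C)(C)C)C(=C)CC[C@@]1(C)[C@H](CC(=O)OC)C2(OCCO2)CC=C1Br | intermediate
15 | alkenyl bromide acid: the acetic acid corresponding to 14 | CC(C)[C@H](CO[Si](C)(C)C(C)(C)C)C(=C)CC[C@@]1(C)[C@H](CC(=O)O)C2(OCCO2)CC=C1Br | intermediate
16 | acid chloride of 15 | CC(C)[C@H](CO[Si](C)(C)C(C)(C)C)C(=C)CC[C@@]1(C)[C@H](CC(=O)Cl)C2(OCCO2)CC=C1Br | intermediate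
17 | ketene from 16 (ring D–CH=C=O) | CC(C)[C@H](CO[Si](C)(C)C(C)(C)C)C(=C)CC[C@@]1(C)[C@H](C=C=O)C2(OCCO2)CC=C1Br | intermediate
18 | tricyclic cyclobutanone (cyclobutanone cis-fused to ring C; ring C trans-fused to ring D; C7–H cis to the C6 arm on C1) | CC(C)[C@H](CO[Si](C)(C)C(C)(C)C)[C@]12CC(=O)[C@H]1[C@H]1[C@](C)(CC2)C(Br)=CCC13OCCO3 | intermediate
19 | oxaspirohexane from 18 (spiro epoxide on the former carbonyl carbon; one spiro epimer drawn, both converge) | CC(C)[C@H](CO[Si](C)(C)C(C)(C)C)[C@]12C[C@]3(CO3)[C@H]1[C@H]1[C@](C)(CC2)C(Br)=CCC14OCCO4 | intermediate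
20 | cis-fused cyclopentanone (ring B ketone; C4 H2 between C3=O and C7) | CC(C)[C@H](CO[Si](C)(C)C(C)(C)C)[C@]12CC(=O)C[C@H]1[C@H]1[C@](C)(CC2)C(Br)=CCC13OCCO3 | intermediate
21 | primary tosylate of 20 (C5–OTs) | CC(C)[C@H](COS(=O)(=O)c1ccc(C)cc1)[C@]12CC(=O)C[C@H]1[C@H]1[C@](C)(CC2)C(Br)=CCC13OCCO3 | intermediate
22 | norbornan-3-one (tetracyclic; 6-exo-isopropyl; ring D bromoalkene ketal) | CC(C)[C@@H]1C[C@@H]2[C@H]3[C@H]4[C@](C)(CC[C@@]31CC2=O)C(Br)=CCC45OCCO5 | intermediate
23 | exo-alcohol ketal (3-exo-OH; dioxolane still on ring D) | CC(C)[C@@H]1C[C@@H]2[C@H]3[C@H]4[C@](C)(CC[C@@]31C[C@H]2O)C(Br)=CCC45OCCO5 | intermediate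
24 | 3-exo-hydroxy ring D ketone (bromoalkene retained) | CC(C)[C@@H]1C[C@@H]2[C@H]3[C@H]4[C@](C)(CC[C@@]31C[C@H]2O)C(Br)=CCC4=O | intermediate
25 | diol alkenyl bromide (axial tertiary OH, equatorial CH3 on ring D) | CC(C)[C@@H]1C[C@@H]2[C@H]3[C@H]4[C@](C)(CC[C@@]31C[C@H]2O)C(Br)=CC[C@@]4(C)O | intermediate
26 | CNP0317598.2 (3-exo-hydroxy-6-exo-isopropylnorbornane fused through C1–C7 to ring C; ring D with equatorial Br, angular CH3 and axial tertiary OH) | CC(C)[C@@H]1C[C@@H]2[C@H]3[C@H]4[C@](C)(CC[C@@]31C[C@H]2O)[C@@H](Br)CC[C@@]4(C)O | target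

**Step count and risks**

Total step count: 19. Longest linear sequence: 16 steps (from 5 through steps 4 to 7, then steps 8 to 19).

Steps most likely to fail:

Step 13. An aldoketene is a weak partner for an unactivated alkene in a six-membered closure, so ketene dimerization or oligomerization may outrun the cycloaddition. The fallback sets out from 15 and uses a keteniminium ion in place of the ketene. Carbodiimide coupling of 15 with dimethylamine should give the N,N-dimethylamide F5. Tf2O and 2,4,6-collidine in 1,2-dichloroethane at reflux should convert it, through the more electrophilic keteniminium ion (a stepwise cationic [2+2] that is known to close six-membered rings where ketenes fail), into the cyclobutaniminium triflate F6. Aqueous NaHCO3 hydrolysis then returns the route at 18.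

Step 8. The adduct enolate may over-react by a second Michael closure onto the ring enone, or the facial selectivity at the new quaternary carbon may be poor. The fallback sets out from 8 and 4 and replaces conjugate addition by direct alkylation. MeMgBr on 8 should give the methyl ketone F1; Cp2TiMe2 methylenation gives the isopropenyl compound F2; a Me2AlCl-promoted ene reaction with formaldehyde gives the homoallylic alcohol F3; Tf2O and 2,6-lutidine at -78 °C give the primary triflate F4. Alkylation of the potassium enolate of 4 (KHMDS, THF, -78 °C) with F4, again anti to the acetate arm, returns the route at 12.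

Step 14. The iodohydrin alkoxide may shift the CH2 carbon (C2) instead of C7, giving the regioisomeric cyclopentanone. The fallback sets out from 18 and adds an electronic bias. Kinetic enolization toward the CH2 (LiHMDS, -78 °C) and chlorination with N-chlorosuccinimide should give the α-chlorocyclobutanone F7. Diazomethane (Et2O/MeOH, 0 °C) then expands the ring by migration of the non-halogenated, more substituted α-carbon C7, giving the α-chlorocyclopentanone F8. Zn in AcOH removes the chlorine and returns the route at 20.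

Further compounds
F1 | step 8 | (3R)-3-{[tert-butyl(dimethyl)silyl]oxymethyl}-4-methylpentan-2-one | CC(C)[C@H](CO[Si](C)(C)C(C)(C)C)C(C)=O
F2 | step 8 | tert-butyl{[(2S)-2-isopropyl-3-methylbut-3-en-1-yl]oxy}dimethylsilane | CC(C)[C@H](CO[Si](C)(C)C(C)(C)C)C(C)=C
F3 | step 8 | (4S)-4-{[tert-butyl(dimethyl)silyl]oxymethyl}-5-methyl-3-methylidenehexan-1-ol | CC(C)[C@H](CO[Si](C)(C)C(C)(C)C)C(=C)CCO
F4 | step 8 | (4S)-4-{[tert-butyl(dimethyl)silyl]oxymethyl}-5-methyl-3-methylidenehexyl trifluoromethanesulfonate | CC(C)[C@H](CO[Si](C)(C)C(C)(C)C)C(=C)CCOS(=O)(=O)C(F)(F)F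
F5 | step 13 | N,N-dimethylamide of acid 15 | CC(C)[C@H](CO[Si](C)(C)C(C)(C)C)C(=C)CC[C@@]1(C)[C@H](CC(=O)N(C)C)C2(OCCO2)CC=C1Br
F6 | step 13 | cyclobutaniminium triflate (18 with C=N+Me2 in place of C=O) | CC(C)[C@H](CO[Si](C)(C)C(C)(C)C)[C@]12CC(=[N+](C)C)[C@H]1[C@H]1[C@](C)(CC2)C(Br)=CCC13OCCO3.[O-]S(=O)(=O)C(F)(F)F
F7 | step 14 | α-chlorocyclobutanone (18 with Cl on the CH2 next to the carbonyl) | CC(C)[C@H](CO[Si](C)(C)C(C)(C)C)[C@]12C(Cl)C(=O)[C@H]1[C@H]1[C@](C)(CC2)C(Br)=CCC13OCCO3
F8 | step 14 | α-chlorocyclopentanone (20 with Cl on C2) | CC(C)[C@H](CO[Si](C)(C)C(C)(C)C)[C@]12C(Cl)C(=O)C[C@H]1[C@H]1[C@](C)(CC2)C(Br)=CCC13OCCO3
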